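**Retrosynthetic overview**
1. Cyclocymopol 15 ← dimethyl ether 13 (oxidative demethylation, then reduction) ← axial alcohol 12 (Appel bromination with inversion) ← ketone 11 (methylenation).
2. Key disconnection: 11 ← one-carbon ring expansion of (S)-3-hydroxy-2,2-dimethylcyclopentanone 7 by a β-oxido carbenoid 1,2-shift in which the quaternary carbon migrates; the ring-enlarged enolate is benzylated in the same flask by benzylic bromide 4.
3. 7 ← CBS desymmetrisation of 2,2-dimethylcyclopentane-1,3-dione 6 ← 2-methylcyclopentane-1,3-dione 5 + MeI.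
4. 4 ← hydroquinone 1 (O-methylation, then ring bromination and bromomethylation in one pot).
5. Ring order: the arene and the cyclopentane are bought; the cyclohexane is made from the cyclopentane in step 5; no other ring is formed.

Assumption: descriptors are read from the given SMILES, i.e. the C–Br carbon is R, the C–CH2Ar carbon is S, and Br and CH2Ar are cis on the ring.

**Step 1**
Reactants: 1 hydroquinone
Product: 2 1,4-dimethoxybenzene
Conditions: MeI (2.5 equiv), K2CO3, acetone, reflux
Reagents that add atoms: iodomethane CI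
Why: Williamson O-methylation of both phenoxides protects the hydroquinone as a base- and organolithium-stable dimethyl ether.

**Step 2**
Reactants: 2 1,4-dimethoxybenzene
Product: 4 1-bromo-4-(bromomethyl)-2,5-dimethoxybenzene, via 2-bromo-1,4-dimethoxybenzene 3 (not isolated)
Conditions: Br2 (1.0 equiv), AcOH, rt; then (CH2O)n, 33% HBr/AcOH, 60 °C
Reagents that add atoms: bromine BrBr; formaldehyde (as paraformaldehyde) C=O; hydrogen bromide Br
Why: Electrophilic aromatic bromination followed by Blanc-type bromomethylation in the same HBr/AcOH medium, the second substitution going para to Br and ortho to OMe as in the known formylation of 3.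

**Step 3**
Reactants: 5 2-methylcyclopentane-1,3-dione
Product: 6 2,2-dimethylcyclopentane-1,3-dione
Conditions: MeI, KOH, H2O/1,4-dioxane, reflux
Reagents that add atoms: iodomethane CI
Why: C-alkylation of the 1,3-dione enolate with MeI builds the gem-dimethyl quaternary carbon.

**Step 4**
Reactants: 6 2,2-dimethylcyclopentane-1,3-dione
Product: 7 (S)-3-hydroxy-2,2-dimethylcyclopentan-1-one
Conditions: (R)-Me-CBS (10 mol %), BH3·THF (0.6 equiv), THF, −20 °C
Reagents that add atoms: none
Why: Corey–Bakshi–Shibata desymmetrising mono-reduction, in which the quaternary carbon acts as the large group so that the (R)-catalyst is predicted to give the (S)-carbinol, the future C–Br carbon before inversion.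

**Step 5**
Reactants: 7 (S)-3-hydroxy-2,2-dimethylcyclopentan-1-one; 4 1-bromo-4-(bromomethyl)-2,5-dimethoxybenzene
Product: 11 (2R,4S)-2-[(4-bromo-2,5-dimethoxyphenyl)methyl]-4-hydroxy-3,3-dimethylcyclohexan-1-one, via dibromomethyl dialkoxide adduct 8 (not isolated), via β-oxido carbenoid 9 (not isolated), via ring-enlarged dilithium enolate 10 (not isolated)
Conditions: CH2Br2 (1.2 equiv), LiTMP (2.2 equiv), THF, −78 °C; n-BuLi (1.1 equiv), −95 → 0 °C; then 4, DMPU, −40 → 0 °C
Reagents that add atoms: dibromomethane BrCBr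
Why: Proposed new method: a one-flask ring expansion–benzylation on an unprotected β-hydroxy ketone, in which LiCHBr2 adds to the ketone of the lithium alkoxide of 7 to give 8, Br/Li exchange gives carbenoid 9, and the alkoxide-driven 1,2-shift of the quaternary carbon (the better migrating group, as in pinacol-type shifts) expels LiBr and delivers the otherwise inaccessible C1=C2 enolate 10 of the cyclohexanone, which is C-benzylated by 4 by axial attack anti to the pseudo-axial C3 methyl on the half-chair with the C4 alkoxide equatorial, setting the benzylic stereocentre 2,4-trans (2R); the closest known reaction types are the Nozaki–Yamamoto β-oxido carbenoid ring enlargement of cycloalkanones (normally ended by protonation) and Fráter–Seebach-type C-alkylation of alkoxide–enolate dianions.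

**Step 6**
Reactants: 11 (2R,4S)-2-[(4-bromo-2,5-dimethoxyphenyl)methyl]-4-hydroxy-3,3-dimethylcyclohexan-1-one
Product: 12 (1S,3S)-3-[(4-bromo-2,5-dimethoxyphenyl)methyl]-2,2-dimethyl-4-methylidenecyclohexan-1-ol
Conditions: Zn, CH2Br2, TiCl4 (Lombardo reagent, excess), THF/CH2Cl2, 0 °C → rt
Reagents that add atoms: dibromomethane BrCBr
Why: Takai–Lombardo methylenation with a non-basic Zn/Ti gem-dimetal reagent converts the hindered ketone to the exocyclic alkene without epimerising the adjacent stereocentre; the free hydroxyl is carried as its titanium alkoxide.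

**Step 7**
Reactants: 12 (1S,3S)-3-[(4-bromo-2,5-dimethoxyphenyl)methyl]-2,2-dimethyl-4-methylidenecyclohexan-1-ol
Product: 13 1-bromo-4-{[(1S,3R)-3-bromo-2,2-dimethyl-6-methylidenecyclohexyl]methyl}-2,5-dimethoxybenzene
Conditions: CBr4, PPh3, pyridine, CH2Cl2, 0 °C → reflux
Reagents that add atoms: carbon tetrabromide BrC(Br)(Br)Br
Why: Appel bromination, in which bromide displaces the axial alkoxyphosphonium group by SN2 with inversion, giving the equatorial (R)-bromide cis to the arylmethyl group.

**Step 8**
Reactants: 13 1-bromo-4-{[(1S,3R)-3-bromo-2,2-dimethyl-6-methylidenecyclohexyl]methyl}-2,5-dimethoxybenzene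
Product: 15 cyclocymopol, via bromoquinone 14 (not isolated)
Conditions: CAN (2.5 equiv), MeCN/H2O, 0 °C; then Na2S2O4, EtOAc/H2O, rt
Reagents that add atoms: water O
Why: Ceric ammonium nitrate oxidative demethylation to the p-quinone followed by dithionite reduction frees the hydroquinone while it is never exposed to acid, so the alkene, the alkyl bromide and both stereocentres are untouched.

**Compound list**
1 | hydroquinone (benzene-1,4-diol) | Oc1ccc(O)cc1 | starting material
2 | 1,4-dimethoxybenzene | COc1ccc(OC)cc1 | intermediate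
3 | 2-bromo-1,4-dimethoxybenzene | COc1ccc(OC)c(Br)c1 | intermediate
4 | 1-bromo-4-(bromomethyl)-2,5-dimethoxybenzene | COc1cc(CBr)c(OC)cc1Br | intermediate
5 | 2-methylcyclopentane-1,3-dione | CC1C(=O)CCC1=O | starting material
6 | 2,2-dimethylcyclopentane-1,3-dione | CC1(C)C(=O)CCC1=O | intermediate
7 | (S)-3-hydroxy-2,2-dimethylcyclopentan-1-one | O=C1CC[C@H](O)C1(C)C | intermediate
8 | dilithium (3S)-1-(dibromomethyl)-2,2-dimethylcyclopentane-1,3-bis(olate), C1 epimers | [Li]OC1(C(Br)Br)CC[C@H](O[Li])C1(C)C | intermediate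
9 | dilithium (3S)-1-[bromo(lithio)methyl]-2,2-dimethylcyclopentane-1,3-bis(olate) (β-oxido carbenoid) | [Li]OC1(C([Li])Br)CC[C@H](O[Li])C1(C)C | intermediate
10 | dilithium (4S)-3,3-dimethylcyclohex-1-ene-1,4-bis(olate) | [Li]OC1=CC(C)(C)[C@@H](O[Li])CC1 | intermediate
11 | (2R,4S)-2-[(4-bromo-2,5-dimethoxyphenyl)methyl]-4-hydroxy-3,3-dimethylcyclohexan-1-one | O=C1CC[C@H](O)C(C)(C)[C@H]1Cc1cc(OC)c(Br)cc1OC | intermediate
12 | (1S,3S)-3-[(4-bromo-2,5-dimethoxyphenyl)methyl]-2,2-dimethyl-4-methylidenecyclohexan-1-ol | C=C1CC[C@H](O)C(C)(C)[C@H]1Cc1cc(OC)c(Br)cc1OC | intermediate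
13 | 1-bromo-4-{[(1S,3R)-3-bromo-2,2-dimethyl-6-methylidenecyclohexyl]methyl}-2,5-dimethoxybenzene | C=C1CC[C@@H](Br)C(C)(C)[C@H]1Cc1cc(OC)c(Br)cc1OC | intermediate
14 | 2-bromo-5-{[(1S,3R)-3-bromo-2,2-dimethyl-6-methylidenecyclohexyl]methyl}cyclohexa-2,5-diene-1,4-dione | C=C1CC[C@@H](Br)C(C)(C)[C@H]1CC1=CC(=O)C(Br)=CC1=O | intermediate
15 | cyclocymopol, 2-bromo-5-{[(1S,3R)-3-bromo-2,2-dimethyl-6-methylidenecyclohexyl]methyl}benzene-1,4-diol | C=C1CC[C@@H](Br)C(C)(C)[C@H]1Cc1cc(O)c(Br)cc1O | target

**Step count and risks**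
Total step count: 8. Longest linear sequence: 6 (steps 3, 4, 5, 6, 7, 8, or equally 1, 2, 5, 6, 7, 8).

Steps most likely to fail:

Step 5 (the proposed new step). Risks are poor addition of LiCHBr2 to the hindered ketone, migration of the CH2 carbon instead of the quaternary one, and proton transfer or O-alkylation during benzylation of the hindered dianion. The fallback uses known stepwise chemistry, sets out from 7 and comes back at 11. Compound 7 is silylated (TBSCl, imidazole) to (S)-3-[(tert-butyldimethylsilyl)oxy]-2,2-dimethylcyclopentan-1-one F1. LiCHBr2 is added and the carbinol (3S)-3-[(tert-butyldimethylsilyl)oxy]-1-(dibromomethyl)-2,2-dimethylcyclopentan-1-ol F2 is isolated. Two equivalents of n-BuLi (classical two-stage Nozaki–Yamamoto enlargement) convert it into lithium (4S)-4-[(tert-butyldimethylsilyl)oxy]-3,3-dimethylcyclohex-1-en-1-olate F3, which is quenched with Me3SiCl and isolated as tert-butyl{[(1S)-2,2-dimethyl-4-[(trimethylsilyl)oxy]cyclohex-3-en-1-yl]oxy}dimethylsilane F4. MeLi regenerates F3 regiospecifically from F4, and benzylation with 4 gives (2R,4S)-2-[(4-bromo-2,5-dimethoxyphenyl)methyl]-4-[(tert-butyldimethylsilyl)oxy]-3,3-dimethylcyclohexan-1-one F5. TBAF then returns to 11. This fallback does not cure a wrong migration sense; it addresses the dianion and trapping problems.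

Step 6. The ketone is hindered on both sides and carries a free hydroxyl, so methylenation may stall. The fallback is a two-stage Peterson olefination that sets out from 11 and comes back at 12: Me3SiCH2MgCl/CeCl3 adds to the ketone to give (2R,4S)-2-[(4-bromo-2,5-dimethoxyphenyl)methyl]-3,3-dimethyl-1-[(trimethylsilyl)methyl]cyclohexane-1,4-diol F6, and KH in THF effects syn-elimination to 12.

Step 7. The alcohol is secondary and neopentylic, so elimination or rearrangement can compete with SN2. The fallback replaces the oxyphosphonium route by sulfonate displacement, sets out from 12 and comes back at 13: Tf2O/pyridine at −30 °C gives (1S,3S)-3-[(4-bromo-2,5-dimethoxyphenyl)methyl]-2,2-dimethyl-4-methylidenecyclohexyl trifluoromethanesulfonate F7, which n-Bu4NBr in toluene displaces with inversion to 13.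

**Further compounds**
F1 | step 5 | (S)-3-[(tert-butyldimethylsilyl)oxy]-2,2-dimethylcyclopentan-1-one | O=C1CC[C@H](O[Si](C)(C)C(C)(C)C)C1(C)C
F2 | step 5 | (3S)-3-[(tert-butyldimethylsilyl)oxy]-1-(dibromomethyl)-2,2-dimethylcyclopentan-1-ol | OC1(C(Br)Br)CC[C@H](O[Si](C)(C)C(C)(C)C)C1(C)C
F3 | step 5 | lithium (4S)-4-[(tert-butyldimethylsilyl)oxy]-3,3-dimethylcyclohex-1-en-1-olate | [Li]OC1=CC(C)(C)[C@@H](O[Si](C)(C)C(C)(C)C)CC1
F4 | step 5 | tert-butyl{[(1S)-2,2-dimethyl-4-[(trimethylsilyl)oxy]cyclohex-3-en-1-yl]oxy}dimethylsilane | C[Si](C)(C)OC1=CC(C)(C)[C@@H](O[Si](C)(C)C(C)(C)C)CC1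
F5 | step 5 | (2R,4S)-2-[(4-bromo-2,5-dimethoxyphenyl)methyl]-4-[(tert-butyldimethylsilyl)oxy]-3,3-dimethylcyclohexan-1-one | O=C1CC[C@H](O[Si](C)(C)C(C)(C)C)C(C)(C)[C@H]1Cc1cc(OC)c(Br)cc1OC
F6 | step 6 | (2R,4S)-2-[(4-bromo-2,5-dimethoxyphenyl)methyl]-3,3-dimethyl-1-[(trimethylsilyl)methyl]cyclohexane-1,4-diol | C[Si](C)(C)CC1(O)CC[C@H](O)C(C)(C)[C@H]1Cc1cc(OC)c(Br)cc1OC
F7 | step 7 | (1S,3S)-3-[(4-bromo-2,5-dimethoxyphenyl)methyl]-2,2-dimethyl-4-methylidenecyclohexyl trifluoromethanesulfonate | C=C1CC[C@H](OS(=O)(=O)C(F)(F)F)C(C)(C)[C@H]1Cc1cc(OC)c(Br)cc1OC
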